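**Plan**

- Retrosynthesis: the ring A hydroxyl is traced back to a formyl group (Dakin-type oxidation). The ring C–O bond on the bromine-flanked oxygen (C2 of ring B) is cut to a diaryliodonium salt, and the ring A–O bond on C1 of ring B to a fluoride displacement. This leaves 3,4,5-tribromocatechol, whose ring B is cut at C1–C6 and C2–C3.
- Enabling feature: ring B (C1–O–ring A, C2–O–ring C, Br on C3, C4 and C5, H on C6) is a catechol with three adjacent bromines and one hydrogen. It maps onto C2–C5 of 2,3,4-tribromothiophene 1,1-dioxide plus a cis-dioxygenated two-carbon unit.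
- Forward: ring B is closed first by [4+2] addition of the dioxide to vinylene carbonate with loss of SO2, then aromatised and freed as the catechol. Ring A is attached at the hydrogen-flanked oxygen, ring C at the bromine-flanked oxygen, and the formyl group becomes the phenol last.
- Stereochemistry: the target is achiral. The only stereocentres are two cis CH–O carbons set by the Z alkene locked in the carbonate ring; they are racemic and are erased in step 4.

Key step: step 3

Remark: the transient sp3 centres of 7 and 8 are carried as racemates with one enantiomer drawn; the pyramidal sulfur of 1-oxide 4 inverts readily and is given no configuration.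

**Route**

Step 1
Reactants: 1 tetrabromothiophene
Product: 3 2,3,4-tribromothiophene, via 3,4,5-tribromo-2-thienyllithium 2 (not isolated)
Conditions: n-BuLi (1.0 equiv), THF, −78 °C; then MeOH, −78 °C to rt
Reagents that add atoms: none
Why: Bromine–lithium exchange is fastest at an α-carbon of the perbrominated thiophene, where sulfur best stabilises the thienyl anion, and protonation of 2 at low temperature leaves the 2,3,4-tribromo pattern (halogen–metal exchange and protonolysis).

Step 2
Reactants: 3 2,3,4-tribromothiophene
Product: 5 2,3,4-tribromothiophene 1,1-dioxide, via 2,3,4-tribromothiophene 1-oxide 4 (not isolated)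
Conditions: (CF3CO)2O, urea·H2O2, MeCN–CH2Cl2, 0 °C to rt
Reagents that add atoms: trifluoroperacetic acid, OOC(=O)C(F)(F)F (formed in the flask from trifluoroacetic anhydride, O=C(OC(=O)C(F)(F)F)C(F)(F)F, and urea–hydrogen peroxide, NC(N)=O.OO; it delivers both sulfone oxygens)
Why: Trifluoroperacetic acid is electrophilic enough to oxidise the sulfur of electron-poor halothiophenes, and the non-aromatic 1-oxide 4 is oxidised faster than 3, so the reaction should run through to the sulfone (peracid S-oxidation of a thiophene).

Step 3
Reactants: 5 2,3,4-tribromothiophene 1,1-dioxide and 6 vinylene carbonate (1,3-dioxol-2-one)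
Product: 8 cis-4,5,6-tribromo-3a,7a-dihydro-1,3-benzodioxol-2-one (racemic), via sulfone-bridged cycloadduct 7 (not isolated)
Conditions: 6 (8 equiv, neat, trace BHT), 5 added in portions, 100 °C, Ar; −SO2
Reagents that add atoms: none
Why: The electron-poor, non-aromatic diene of 5 (C2=C3–C4=C5) adds suprafacially to the C=C of 6 in a concerted [4+2] cycloaddition of inverse electron demand, and the 7-thiabicyclo[2.2.1]heptene sulfone 7 then expels SO2 in a retro-cheletropic step. The closest known reaction type is the Diels–Alder/SO2-extrusion sequence of tetrahalothiophene 1,1-dioxides with alkenes, which gives halogenated cyclohexa-1,3-dienes. Ring B is closed by intermolecular cycloaddition that forms its C2–C3 and C1–C6 bonds, while the carbonate ring is carried in intact as a cis-fused annulation. The two new CH–O stereocentres are cis because the Z alkene geometry is locked in the five-membered carbonate and both bonds form on one face of it; they arise as a racemate, endo versus exo in 7 is lost with the bridge, and both centres disappear in step 4. The step needs cycloaddition to outrun [4+2] dimerisation of 5, which the large excess of neat 6 and portionwise addition of 5 should secure; no regiochemistry arises because 6 is symmetrical, and the diene alone places Br on C3–C5 and H on C6.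

Step 4
Reactants: 8 cis-4,5,6-tribromo-3a,7a-dihydro-1,3-benzodioxol-2-one
Product: 9 4,5,6-tribromo-1,3-benzodioxol-2-one
Conditions: DDQ (1.5 equiv), chlorobenzene, reflux
Reagents that add atoms: none
Why: DDQ removes hydride from one of the doubly allylic, oxygen-bearing C–H bonds and the resulting cation loses the neighbouring proton, so the gain of aromaticity should drive dehydrogenation under neutral conditions in which neither carbonate oxygen is eliminated (quinone dehydrogenation of a dihydroarene).

Step 5
Reactants: 9 4,5,6-tribromo-1,3-benzodioxol-2-one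
Product: 10 3,4,5-tribromobenzene-1,2-diol
Conditions: 1 M HCl (aq), THF, 50 °C, Ar
Reagents that add atoms: none
Why: The strained aryl cyclic carbonate is hydrolysed by acyl–oxygen cleavage with loss of CO2, and the acidic medium keeps the air-sensitive catechol protonated (acid-catalysed carbonate hydrolysis).

Step 6
Reactants: 10 3,4,5-tribromobenzene-1,2-diol and 11 3,5-dibromo-2-fluorobenzaldehyde
Product: 13 3,5-dibromo-2-(3,4,5-tribromo-2-hydroxyphenoxy)benzaldehyde, via disodium 3,4,5-tribromocatecholate 12 (not isolated)
Conditions: NaH (2.1 equiv), DMF, 0 °C to rt; then 11 (1.0 equiv), rt to 50 °C; aq. HCl work-up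
Reagents that add atoms: none
Why: Nucleophilic aromatic substitution (addition–elimination) at the fluorine-bearing carbon activated by the ortho formyl group: in dianion 12 the more basic, unhindered oxygen on C1 (next to C6–H) attacks, and because the bromine-flanked oxygen on C2 is the more stable phenoxide, any Smiles equilibration of the formyl-activated ring between the two oxygens should funnel to the same isomer 13.

Step 7
Reactants: 14 2,4-dibromo-1-iodobenzene
Product: 16 (2,4-dibromophenyl)(2,4,6-trimethoxyphenyl)iodonium tosylate, via 2,4-dibromo-1-[hydroxy(tosyloxy)iodo]benzene 15 (not isolated)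
Conditions: mCPBA, TsOH·H2O, MeCN, 77 °C; then 1,3,5-trimethoxybenzene, rt
Reagents that add atoms: 1,3,5-trimethoxybenzene, COc1cc(OC)cc(OC)c1; p-toluenesulfonic acid monohydrate, Cc1ccc(cc1)S(=O)(=O)O.O
Why: mCPBA and TsOH oxidise the aryl iodide to the hydroxy(tosyloxy)iodoarene 15, a trivalent iodine electrophile that substitutes the very electron-rich trimethoxybenzene at carbon (one-pot synthesis of unsymmetrical diaryliodonium salts).

Step 8
Reactants: 13 3,5-dibromo-2-(3,4,5-tribromo-2-hydroxyphenoxy)benzaldehyde and 16 (2,4-dibromophenyl)(2,4,6-trimethoxyphenyl)iodonium tosylate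
Product: 17 3,5-dibromo-2-[3,4,5-tribromo-2-(2,4-dibromophenoxy)phenoxy]benzaldehyde
Conditions: K2CO3 (1.5 equiv), MeCN, 50 °C
Reagents that add atoms: none
Why: Metal-free O-arylation with a diaryliodonium salt: the phenoxide of 13 exchanges onto trivalent iodine and ligand coupling transfers the electron-poorer, ortho-substituted 2,4-dibromophenyl group rather than the trimethoxyphenyl dummy, a process that tolerates doubly ortho-substituted bromophenoxides, while the mild carbonate base and moderate temperature disfavour aryne formation and migration of ring A.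

Step 9
Reactants: 17 3,5-dibromo-2-[3,4,5-tribromo-2-(2,4-dibromophenoxy)phenoxy]benzaldehyde
Product: 19 bromoiesol A (3,5-dibromo-2-[3,4,5-tribromo-2-(2,4-dibromophenoxy)phenoxy]phenol), via aryl formate 18 (not isolated)
Conditions: mCPBA (1.5 equiv), CH2Cl2, 0 °C to rt; aq. Na2SO3/NaHCO3 wash; then MeOH, HCl (cat.), rt
Reagents that add atoms: 3-chloroperoxybenzoic acid (mCPBA), OOC(=O)c1cccc(Cl)c1
Why: Baeyer–Villiger (Dakin-type) oxidation: in the Criegee adduct of the aldehyde the aryl group, made migratory by its ortho aryloxy donor, shifts to oxygen to give formate 18, whose acid methanolysis releases the ring A phenol and completes the target.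

**Compound list**

1 | tetrabromothiophene | Brc1sc(Br)c(Br)c1Br | starting material
2 | 3,4,5-tribromo-2-thienyllithium | [Li]c1sc(Br)c(Br)c1Br | intermediate
3 | 2,3,4-tribromothiophene | Brc1csc(Br)c1Br | intermediate
4 | 2,3,4-tribromothiophene 1-oxide | O=S1C=C(Br)C(Br)=C1Br | intermediate
5 | 2,3,4-tribromothiophene 1,1-dioxide | O=S1(=O)C=C(Br)C(Br)=C1Br | intermediate
6 | vinylene carbonate (1,3-dioxol-2-one) | O=C1OC=CO1 | starting material
7 | 4,5,6-tribromo-3a,4,7,7a-tetrahydro-4,7-epithio-1,3-benzodioxol-2-one 8,8-dioxide (sulfone-bridged cycloadduct; racemic, endo isomer drawn) | O=C1O[C@@H]2[C@H](O1)[C@]3(Br)C(Br)=C(Br)[C@H]2S3(=O)=O | intermediate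
8 | cis-4,5,6-tribromo-3a,7a-dihydro-1,3-benzodioxol-2-one (racemic, one enantiomer drawn) | O=C1O[C@@H]2C=C(Br)C(Br)=C(Br)[C@@H]2O1 | intermediate
9 | 4,5,6-tribromo-1,3-benzodioxol-2-one | O=C1Oc2cc(Br)c(Br)c(Br)c2O1 | intermediate
10 | 3,4,5-tribromobenzene-1,2-diol | Oc1cc(Br)c(Br)c(Br)c1O | intermediate
11 | 3,5-dibromo-2-fluorobenzaldehyde | O=Cc1cc(Br)cc(Br)c1F | starting material
12 | disodium 3,4,5-tribromocatecholate | [Na+].[Na+].[O-]c1cc(Br)c(Br)c(Br)c1[O-] | intermediate
13 | 3,5-dibromo-2-(3,4,5-tribromo-2-hydroxyphenoxy)benzaldehyde | O=Cc1cc(Br)cc(Br)c1Oc1cc(Br)c(Br)c(Br)c1O | intermediate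
14 | 2,4-dibromo-1-iodobenzene | Brc1ccc(I)c(Br)c1 | starting material
15 | 2,4-dibromo-1-[hydroxy(tosyloxy)iodo]benzene | OI(OS(=O)(=O)c1ccc(C)cc1)c1ccc(Br)cc1Br | intermediate
16 | (2,4-dibromophenyl)(2,4,6-trimethoxyphenyl)iodonium tosylate | COc1cc(OC)c([I+]c2ccc(Br)cc2Br)c(OC)c1.Cc1ccc(cc1)S(=O)(=O)[O-] | intermediate
17 | 3,5-dibromo-2-[3,4,5-tribromo-2-(2,4-dibromophenoxy)phenoxy]benzaldehyde | O=Cc1cc(Br)cc(Br)c1Oc1cc(Br)c(Br)c(Br)c1Oc1ccc(Br)cc1Br | intermediate
18 | 3,5-dibromo-2-[3,4,5-tribromo-2-(2,4-dibromophenoxy)phenoxy]phenyl formate | O=COc1cc(Br)cc(Br)c1Oc1cc(Br)c(Br)c(Br)c1Oc1ccc(Br)cc1Br | intermediate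
19 | bromoiesol A, 3,5-dibromo-2-[3,4,5-tribromo-2-(2,4-dibromophenoxy)phenoxy]phenol | Oc1cc(Br)cc(Br)c1Oc1cc(Br)c(Br)c(Br)c1Oc1ccc(Br)cc1Br | target

**Step count**

Total steps: 9. Longest linear sequence: 8 steps (steps 1–6, 8 and 9 from tetrabromothiophene); step 7 is a one-step side branch.

**Steps most likely to fail**

1. Step 4. Hydride abstraction from the electron-poor tribromodiene may be slower than thermal or acid-promoted loss of a carbonate oxygen, so that the ring aromatises by elimination to a bromophenol or does not aromatise at all. Fallback, setting out from 8 and replacing steps 4 and 5: transesterification with MeOH and catalytic K2CO3 at 0 °C should release cis-3,4,5-tribromocyclohexa-3,5-diene-1,2-diol F1. Oxidation of one allylic carbinol with IBX in DMSO at rt, which does not cleave glycols, should give 3,4,5-tribromo-6-hydroxycyclohexa-2,4-dien-1-one F2. This keto tautomer enolises at once to catechol 10, where the route is rejoined; a Na2S2O4 wash returns any o-quinone formed by over-oxidation.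

2. Step 6. If dianion formation is incomplete or ion pairing levels the two sites, attack may occur through the bromine-flanked oxygen or at both oxygens, giving the regioisomeric or the doubly arylated ether. Fallback, setting out from 10 and replacing steps 6 and 8 by the reverse order: with only one equivalent of K2CO3 in MeCN the charge sits on the more acidic bromine-flanked oxygen, and arylation of this monoanion with 16 should give 3,4,5-tribromo-2-(2,4-dibromophenoxy)phenol F3, whose unactivated ring C cannot migrate. The remaining hydroxyl then displaces fluoride from 11 (K2CO3, DMAc, 80 °C) to give 17, where the route is rejoined.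

3. Step 8. The formyl-activated ring A may migrate to the other catechol oxygen by Smiles rearrangement before arylation, and ligand coupling at the doubly ortho-substituted phenoxide may be slow enough for the iodonium salt to decompose. Fallback, setting out from 13: acetalisation with ethylene glycol and catalytic TsOH in refluxing toluene (Dean–Stark) should give 2,3,4-tribromo-6-[2,4-dibromo-6-(1,3-dioxolan-2-yl)phenoxy]phenol F4, in which ring A is no longer activated for ipso attack. Arylation with 16 (K2CO3, MeCN, 60 °C) should give 2-{3,5-dibromo-2-[3,4,5-tribromo-2-(2,4-dibromophenoxy)phenoxy]phenyl}-1,3-dioxolane F5, and aqueous HCl in THF returns aldehyde 17, where the route is rejoined.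

**Further compounds**

F1 | step 4 | cis-3,4,5-tribromocyclohexa-3,5-diene-1,2-diol (racemic) | O[C@@H]1C=C(Br)C(Br)=C(Br)[C@@H]1O
F2 | step 4 | 3,4,5-tribromo-6-hydroxycyclohexa-2,4-dien-1-one (racemic, not isolated) | O=C1C=C(Br)C(Br)=C(Br)[C@@H]1O
F3 | step 6 | 3,4,5-tribromo-2-(2,4-dibromophenoxy)phenol | Oc1cc(Br)c(Br)c(Br)c1Oc1ccc(Br)cc1Br
F4 | step 8 | 2,3,4-tribromo-6-[2,4-dibromo-6-(1,3-dioxolan-2-yl)phenoxy]phenol | Oc1c(Br)c(Br)c(Br)cc1Oc1c(Br)cc(Br)cc1C1OCCO1
F5 | step 8 | 2-{3,5-dibromo-2-[3,4,5-tribromo-2-(2,4-dibromophenoxy)phenoxy]phenyl}-1,3-dioxolane | Brc1ccc(Oc2c(Br)c(Br)c(Br)cc2Oc2c(Br)cc(Br)cc2C2OCCO2)c(Br)c1
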